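**Assumption:** iridoid numbering is used for discussion (C1 acetal, O2, C3=C4, C5/C9 ring fusion, C6–C8 cyclopentane, C10 = CH2OH on C8, C11 = CH2O on C4). The target SMILES corresponds to (1S,4aS,6S,7R,7aS).

## Retrosynthetic overview

- Last bonds: the C1–O isovalerate, then removal of two silyl ethers from a bicyclic lactol.
- Both rings form in one operation from an acyclic dialdehyde: the cyclopentane (C5–C9 bond) and then the dihydropyran (O2–C1 bond), by an intramolecular enamine/enal hetero-Diels–Alder reaction.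
- The dialdehyde is cut at C4=C5 by cross-metathesis into two halves of comparable size: an aldehyde–alkene carrying C1 and C5–C10 with both stereocentres set, and an acrolein carrying C3, C4, C11 and the first isovalerate.
- In the stereochemical half, C8 comes from a Sharpless epoxidation, C7 from a Brown allylation and C1 from dithiane opening of the epoxide. Both halves start from 2-methylidenepropane-1,3-diol.

## Route

**Step 1**
Reactants: 1, 2-methylidenepropane-1,3-diol
Product: 2, 2-({[tert-butyl(dimethyl)silyl]oxy}methyl)prop-2-en-1-ol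
Conditions: NaH (1.0 equiv), THF, 0 °C; TBSCl (1.0 equiv), 0 °C→rt
Reagents that add atoms: TBSCl, CC(C)(C)[Si](C)(C)Cl
Why: Monosilylation of a symmetrical diol through its monosodium alkoxide; no stereocentre is formed.

**Step 2**
Reactants: 2
Product: 3, [(2R)-2-({[TBS]oxy}methyl)oxiran-2-yl]methanol
Conditions: Ti(OiPr)4 (10 mol%), D-(−)-DET (12 mol%), t-BuOOH, 4 Å MS, CH2Cl2, −20 °C
Reagents that add atoms: tert-butyl hydroperoxide, CC(C)(C)OO
Why: Sharpless asymmetric epoxidation of a 2-substituted allylic alcohol; D-(−)-tartrate (the enantiomer that gives (R)-glycidol from allyl alcohol) sets the quaternary centre that becomes C8.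

**Step 3**
Reactants: 3
Product: 4, (2R)-2-({[TBS]oxy}methyl)oxirane-2-carbaldehyde
Conditions: SO3·pyridine, DMSO, iPr2NEt, CH2Cl2, 0 °C
Reagents that add atoms: none
Why: Parikh–Doering oxidation; the aldehyde has no α-hydrogen, so the stereocentre cannot epimerise.

**Step 4**
Reactants: 4
Product: 5, (1S)-1-[(2R)-2-({[TBS]oxy}methyl)oxiran-2-yl]but-3-en-1-ol
Conditions: Ipc2B(allyl) [enantiomer chosen for the configuration of 5; from Ipc2BOMe and allylMgBr], Et2O, −78 °C; then ethanolamine
Reagents that add atoms: allylmagnesium bromide, C=CC[Mg]Br (allyl delivered through the chiral borane)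
Why: Brown asymmetric allylboration; the reagent sets C7 as S (Si-face attack), and the Felkin–Anh preference (epoxide C–O anti to the nucleophile) points the same way.

**Step 5**
Reactants: 5
Product: 6, (2R,3S)-1-{[TBS]oxy}-2-(1,3-dithian-2-ylmethyl)hex-5-ene-2,3-diol
Conditions: 1,3-dithiane (2.5 equiv), n-BuLi, THF, −30 °C; then 5, −30→0 °C
Reagents that add atoms: 1,3-dithiane, C1CSCSC1 (as 2-lithio-1,3-dithiane)
Why: Corey–Seebach SN2 opening of the 2,2-disubstituted epoxide at its CH2 terminus installs C1 as a masked aldehyde; the C8–O bond is untouched, so configuration is retained.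

**Step 6**
Reactants: 6
Product: 7, (2R,3S)-1-{[TBS]oxy}-2-(1,3-dithian-2-ylmethyl)-2-hydroxyhex-5-en-3-yl acetate
Conditions: Ac2O (1.2 equiv), pyridine, DMAP (cat.), CH2Cl2, 0 °C
Reagents that add atoms: acetic anhydride, CC(=O)OC(C)=O
Why: Chemoselective acetylation of the secondary alcohol; the tertiary alcohol does not react under these conditions.

**Step 7**
Reactants: 7
Product: 8, (2R,3S)-1-{[TBS]oxy}-2-(1,3-dithian-2-ylmethyl)-2-[(triethylsilyl)oxy]hex-5-en-3-yl acetate
Conditions: TESOTf, 2,6-lutidine, CH2Cl2, −78→0 °C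
Reagents that add atoms: triethylsilyl triflate, CC[Si](CC)(CC)OS(=O)(=O)C(F)(F)F
Why: Silyl triflate silylation of the tertiary alcohol, which protects the future β-oxygenated aldehyde from elimination and from acetal formation later.

**Step 8**
Reactants: 8
Product: 9, (3R,4S)-4-acetoxy-3-({[TBS]oxy}methyl)-3-[(triethylsilyl)oxy]hept-6-enal
Conditions: MeI, CaCO3, MeCN/H2O (9:1), 45 °C
Reagents that add atoms: water, O
Why: S-alkylative hydrolysis of the dithiane under near-neutral conditions releases the C1 aldehyde without touching the acetate, silyl ethers or alkene.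

**Step 9**
Reactants: 1 (3 equiv)
Product: 10, 2-(hydroxymethyl)prop-2-en-1-yl 3-methylbutanoate
Conditions: isovaleryl chloride (1 equiv), pyridine, CH2Cl2, −20 °C
Reagents that add atoms: isovaleryl chloride, CC(C)CC(Cl)=O
Why: Statistical monoacylation of the symmetrical diol, used in excess and recovered.

**Step 10**
Reactants: 10
Product: 11, 2-formylprop-2-en-1-yl 3-methylbutanoate
Conditions: MnO2, CH2Cl2, rt (used directly)
Reagents that add atoms: none
Why: Selective MnO2 oxidation of the allylic alcohol to the 2-substituted acrolein.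

**Step 11 (fragment coupling)**
Reactants: 9 and 11 (3 equiv)
Product: 12, (2E,5S,6R)-5-acetoxy-6-({[TBS]oxy}methyl)-2-{[(3-methylbutanoyl)oxy]methyl}-6-[(triethylsilyl)oxy]oct-2-enedial
Conditions: Hoveyda–Grubbs II (7.5 mol%), CH2Cl2, 40 °C
Reagents that add atoms: none (ethylene is lost)
Why: Olefin cross-metathesis of a terminal alkene with a 2-substituted acrolein, which does not homodimerise; as with methacrolein, the E enal (CHO trans to the chain) is expected.

**Step 12 (both rings)**
Reactants: 12
Product: 13, (4aS,6S,7R,7aS)-6-acetoxy-1-hydroxy-4-{[(3-methylbutanoyl)oxy]methyl}-7-({[TBS]oxy}methyl)-7-[(triethylsilyl)oxy]-1,4a,5,6,7,7a-hexahydrocyclopenta[c]pyran (lactol, mainly the 1R anomer with OH cis to H-7a)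
Conditions: PhNHMe (1.1 equiv), 4 Å MS, MeCN, 0 °C→rt; then TsOH·H2O (cat.), THF/H2O, 0 °C
Reagents that add atoms: water, O (the C1–OH oxygen; N-methylaniline is lost on hydrolysis)
Why: Schreiber-type intramolecular inverse-demand hetero-Diels–Alder of the C1 enamine onto the enal gives the cis-fused N,O-aminal, which is hydrolysed to the lactol; C5 and C9 are set by the new ring forming on the face opposite the C7 acetate and the C8 CH2OTBS group.

**Step 13**
Reactants: 13
Product: 14, (1S,4aS,6S,7R,7aS)-6-acetoxy-4-{[(3-methylbutanoyl)oxy]methyl}-7-({[TBS]oxy}methyl)-7-[(triethylsilyl)oxy]-1,4a,5,6,7,7a-hexahydrocyclopenta[c]pyran-1-yl 3-methylbutanoate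
Conditions: isovaleryl chloride, pyridine, DMAP (cat.), CH2Cl2, −20→0 °C
Reagents that add atoms: isovaleryl chloride, CC(C)CC(Cl)=O
Why: Anomeric O-acylation; the ester is expected on the convex face, trans to the C7a–C7 bond, which is both the anomerically preferred and the less hindered position, giving 1S.

**Step 14**
Reactants: 14
Product: 15, target
Conditions: HF·pyridine, excess pyridine, THF, 0 °C→rt
Reagents that add atoms: none
Why: Buffered fluoride desilylation removes the primary TBS and tertiary TES ethers while the three esters, the acyl acetal and the enol ether are left intact.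

## Compound list

1 | 2-methylidenepropane-1,3-diol | C=C(CO)CO | starting material
2 | 2-({[TBS]oxy}methyl)prop-2-en-1-ol | C=C(CO)CO[Si](C)(C)C(C)(C)C | intermediate
3 | [(2R)-2-({[TBS]oxy}methyl)oxiran-2-yl]methanol | OC[C@@]1(CO1)CO[Si](C)(C)C(C)(C)C | intermediate
4 | (2R)-2-({[TBS]oxy}methyl)oxirane-2-carbaldehyde | O=C[C@@]1(CO1)CO[Si](C)(C)C(C)(C)C | intermediate
5 | (1S)-1-[(2R)-2-({[TBS]oxy}methyl)oxiran-2-yl]but-3-en-1-ol | C=CC[C@H](O)[C@@]1(CO1)CO[Si](C)(C)C(C)(C)C | intermediate
6 | (2R,3S)-1-{[TBS]oxy}-2-(1,3-dithian-2-ylmethyl)hex-5-ene-2,3-diol | C=CC[C@H](O)[C@@](O)(CC1SCCCS1)CO[Si](C)(C)C(C)(C)C | intermediate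
7 | (2R,3S)-1-{[TBS]oxy}-2-(1,3-dithian-2-ylmethyl)-2-hydroxyhex-5-en-3-yl acetate | C=CC[C@H](OC(C)=O)[C@@](O)(CC1SCCCS1)CO[Si](C)(C)C(C)(C)C | intermediate
8 | (2R,3S)-1-{[TBS]oxy}-2-(1,3-dithian-2-ylmethyl)-2-[(triethylsilyl)oxy]hex-5-en-3-yl acetate | C=CC[C@H](OC(C)=O)[C@@](O[Si](CC)(CC)CC)(CC1SCCCS1)CO[Si](C)(C)C(C)(C)C | intermediate
9 | (3R,4S)-4-acetoxy-3-({[TBS]oxy}methyl)-3-[(triethylsilyl)oxy]hept-6-enal | C=CC[C@H](OC(C)=O)[C@@](O[Si](CC)(CC)CC)(CC=O)CO[Si](C)(C)C(C)(C)C | intermediate
10 | 2-(hydroxymethyl)prop-2-en-1-yl 3-methylbutanoate | C=C(CO)COC(=O)CC(C)C | intermediate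
11 | 2-formylprop-2-en-1-yl 3-methylbutanoate | C=C(C=O)COC(=O)CC(C)C | intermediate
12 | (2E,5S,6R)-5-acetoxy-6-({[TBS]oxy}methyl)-2-{[(3-methylbutanoyl)oxy]methyl}-6-[(triethylsilyl)oxy]oct-2-enedial | O=C/C(COC(=O)CC(C)C)=C/C[C@H](OC(C)=O)[C@@](O[Si](CC)(CC)CC)(CC=O)CO[Si](C)(C)C(C)(C)C | intermediate
13 | 1-hydroxy lactol, 7-O-TES, 7-CH2OTBS (major 1R anomer shown) | CC(=O)O[C@H]1C[C@@H]2C(COC(=O)CC(C)C)=CO[C@@H](O)[C@@H]2[C@@]1(O[Si](CC)(CC)CC)CO[Si](C)(C)C(C)(C)C | intermediate
14 | bis-silyl-protected derivative of the target | CC(=O)O[C@H]1C[C@@H]2C(COC(=O)CC(C)C)=CO[C@@H](OC(=O)CC(C)C)[C@@H]2[C@@]1(O[Si](CC)(CC)CC)CO[Si](C)(C)C(C)(C)C | intermediate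
15 | (1S,4aS,6S,7R,7aS)-6-acetoxy-7-hydroxy-7-(hydroxymethyl)-4-{[(3-methylbutanoyl)oxy]methyl}-1,4a,5,6,7,7a-hexahydrocyclopenta[c]pyran-1-yl 3-methylbutanoate | CC(=O)O[C@H]1C[C@@H]2C(COC(=O)CC(C)C)=CO[C@@H](OC(=O)CC(C)C)[C@@H]2[C@@]1(O)CO | target

## Step count and risks

Total steps: 14. Longest linear sequence: 12 (steps 1–8, then 11–14); the acrolein half (steps 9–10) is made in parallel.

Steps most likely to fail:

1. **Step 12 (ring-forming hetero-Diels–Alder).** Facial selectivity depends on the C7/C8 substituents, and the allylic isovalerate could be lost by SN2′ or E1cB. Fallback: carry C11 as a silyl ether (metathesis partner 2-(silyloxymethyl)acrolein), form the cyclopentane by a catalyst-controlled proline or diarylprolinol-ether intramolecular Michael addition followed by separate lactolisation, and install both isovalerates afterwards.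
2. **Step 11 (cross-metathesis with a hindered, electron-poor 1,1-disubstituted enal).** Fallback: metathesise 9 with acrolein (a more reactive, less hindered partner), cyclise and acylate the resulting C4-unsubstituted iridoid, then add C11 by Vilsmeier–Haack formylation of the enol ether, Luche reduction and isovaleroylation.
3. **Step 14 (global desilylation next to an acyl acetal and enol ether).** Risks are acetate migration and acid-induced 3,8-oxa-bridging. Fallback: change the protecting-group plan by removing the silyl groups at the lactol stage (13) and acylating C1–OH with the 8,10-diol masked in situ as its phenylboronate, released on work-up with pinacol.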